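The vessel is closed, stirred and held at one temperature; substrate, partner, second reagent and third reagent go in and product comes out, and the birch and oak runs differ in their substrate.

| setting | birch | oak | Thursday's | Monday's |
|---|---|---|---|---|
| substrate | 11 mM | 60 mM | 10 mM | 40 mM |
| partner | 12 mM | 12 mM | 12.0 mM | 12.0 mM |
| second reagent | 8 mM | 8 mM | 8.00 mM | 8.00 mM |
| third reagent | 12 mM | 12 mM | 12.0 mM | 12.0 mM |
| remark | run made earlier | run made earlier |  |  |
| time |  |  | 12 d | 40 d |

| run | time / d | product / % | substrate / % |
|---|---|---|---|
| birch | 1.04 | 10.9 | 16.8 |
| birch | 1.67 | 15.5 | 8.9 |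
| birch | 3.00 | 18.0 | 2.6 |
| birch | 6.00 | 18.9 | 0.1 |
| birch | 12.0 | 18.9 | 0 |
| oak | 2.50 | 4.5 | 6.2 |
| oak | 5.00 | 4.0 | 3.5 |
| oak | 8.00 | 5.2 | 2.2 |
| oak | 10.0 | 4.5 | 2.5 |
| oak | 12.0 | 4.5 | 2.8 |

(standard deviation of a reading: 0.5 percentage points)

- the flask that ends with the higher amount of product, in percent of the substrate charged, or "neither" when 2 percentage points or less lies between them (Thursday's / Monday's / neither)
- final product, as a percentage of the substrate charged, in Thursday's
- final product, as a percentage of the substrate charged, in Monday's

In the birch run, product gains 1.15 mM d⁻¹ up to the first reading, 0.803 mM d⁻¹ up to the second and 0.207 mM d⁻¹ up to the third, so the thing to watch is how this rate fades. The gap between product and its level in birch shrinks from 8 percentage points at 1.04 d to 0.9 points at 3.00 d, which gives 0.622 d as the fading half-life, the time in which that gap halves, read as an apparent first-order half-life. The oak run, with 5.45 times birch's substrate, reads level within its scatter from 2.50 d on, where that half-life leaves a gap of 0.28 points, less than the scatter of 0.5 points, so I carry it over to both new flasks. Thursday's time holds 19.3 fading half-lives and Monday's 64.3, so I expect each to end on its plateau. Between the last readings of birch and oak, whose other three charges are the same, the product moves from 2.08 mM to 2.70 mM, a correction that I write, for those charges held, as the substrate charge raised to the power 0.154. My reckoning then gives 2.05 mM, or 20.5%, for Thursday's, and 2.54 mM, or 6.34%, for Monday's.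

The forecast names Thursday's as the flask that ends higher, with 19.8% (from 18.5% to 21.5%) for Thursday's and 8.2% (from 6.5% to 9.8%) for Monday's, and it reads oak's stall as “something dying after about 56 mM of turnover, not with time”; my Monday's figure is lower than its own.

Thursday's ends at 20.1% and Monday's at 7.01%, so Thursday's gives more, as forecast.

    third reagent → decomposed reagent (k = 0.0440 h⁻¹)
    second reagent + intermediate A → intermediate B (k = 25.0 M⁻¹ h⁻¹)
    2 substrate → homo dimer (k = 1.90 M⁻¹ h⁻¹)
    substrate + partner → intermediate A (k = 7.60 M⁻¹ h⁻¹)
    third reagent + intermediate B → product (k = 3.50 M⁻¹ h⁻¹)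

Monday's stands at 7.01% by 20.0 d, which is 32.2 fading half-lives, and at 7.01% by 40.0 d. The forecast's range for Thursday's is not met by the neighbour of Thursday's with 2.0 mM of second reagent in place of 8.00 mM: after the same 19.3 fading half-lives, counted with birch's reading, it gives 7.83%, below that range's low end of 18.5%. At its end, intermediate A holds 59.2% of the substrate charged.

All runs come from a simulation for an exercise, and the scatter is random.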